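## Retrosynthetic overview
- **C3–C4, last step:** the side-chain Grignard reagent adds to methyl crotonate under Cu/Josiphos catalysis. This sets (R)-C3 and brings in the ester.
- **C8–C9:** B-alkyl Suzuki coupling of the 9-BBN adduct of a 4-vinylfuran with (E)-5-iodo-4-methylpent-4-en-1-ol. The E-C7=C8 bond comes from Zr-catalysed carboalumination of pent-4-yn-1-ol.
- **Central furan:** closed at O1–C2. A propargyl-alcohol-derived alkoxide attacks the former CBr2 carbon of 3-(2,2-dibromoethenyl)furan after C2–C3 coupling. Tautomerisation then creates the CH2 bridge (new [4+1] annulation).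
- **Ring order:** the 3-furyl ring is bought as furan-3-carbaldehyde. The 2,4-disubstituted furan is the only ring made (step 2).

**Locants:** C1–C10 are the decenoate chain of the target. In the central furan, O1 is the oxygen, C2 carries CH2-furyl and C4 carries the chain.

**Assumption:** the (S,R_p) enantiomer of Josiphos SL-J001 is taken as the one that sends a linear alkyl Grignard reagent to the Si face of C3 of methyl crotonate. A pilot run with n-hexylMgBr checks this. If the sense is opposite, the mirror-image ligand (also a catalogue item) is used and nothing else changes.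

## Route

Step 1
Reactants: 1 furan-3-carbaldehyde; 2 carbon tetrabromide
Product: 3 3-(2,2-dibromoethenyl)furan
Conditions: CBr4 (2 equiv), PPh3 (4 equiv), CH2Cl2, 0 °C, 1 h
Reagents that add atoms: carbon tetrabromide 2, BrC(Br)(Br)Br
Why: Ramirez dibromo-olefination (first stage of the Corey–Fuchs sequence), in which Ph3P=CBr2 made in situ undergoes a Wittig reaction with the aldehyde while the furan is inert at 0 °C; no stereocentre is formed.

Step 2
Reactants: 4 prop-2-yn-1-ol; 5 vinylmagnesium bromide; 3 3-(2,2-dibromoethenyl)furan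
Product: 10 4-ethenyl-2-(furan-3-ylmethyl)furan, via dimagnesiated dienolate 6 (not isolated), via alkenylzinc alkoxide 7 (not isolated), via bromodienolate 8 (not isolated), via alkylidene-dihydrofuran 9 (not isolated)
Conditions: 4 (1.3 equiv), 5 (2.8 equiv), CuI (10 mol %), THF, −10 °C→rt; ZnBr2 (1.5 equiv), 0 °C; 3 (1.0 equiv), PdCl2(DPEphos) (5 mol %), rt; KOt-Bu (3 equiv), t-BuOH, 50 °C; H2O
Reagents that add atoms: vinylmagnesium bromide 5, C=C[Mg]Br
Why: Proposed new method: a formal [4+1] furan annulation in which the O–C–C=C–metal unit from the known Cu-catalysed, alkoxide-directed anti-carbomagnesiation of propargyl alcohol (metal held cis to CH2O by chelation) acts as a C,O-dinucleophile and the CBr2 carbon of 3 as a 1,1-dielectrophile; after Mg→Zn exchange, Pd(0) inserts into the less hindered C–Br trans to the furyl group and couples with retention to give 8, which places the alkoxide in a 5-exo relation to the remaining C–Br, so KOt-Bu closes the ring at O1–C2 either by Cu/Pd-mediated intramolecular O-vinylation or by anti-E2 loss of HBr (H and Br are trans in 8) followed by 5-exo-dig alkoxide addition to the (Z)-enynolate, both channels giving 9, which base tautomerises (H from C5 to the exocyclic carbon) to aromatic 10; the closest known reaction types are the trans-selective Negishi mono-coupling of 1,1-dibromoalkenes, tandem C–C/C–O couplings of gem-dibromoolefins to benzofurans, and the base-mediated (Z)-2-en-4-yn-1-ol to furan cycloisomerisation, whereas the intermolecular union of a carbometalation-derived oxametallacycle with a gem-dibromoolefin is, as far as I know, not described.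

Step 3
Reactants: 11 pent-4-yn-1-ol; 12 trimethylaluminium
Product: 14 (4E)-5-iodo-4-methylpent-4-en-1-ol, via alkenylalane 13 (not isolated)
Conditions: AlMe3 (3 equiv), Cp2ZrCl2 (25 mol %), CH2Cl2, 0 °C→rt, 16 h; I2, THF, −30→0 °C; H2O
Reagents that add atoms: trimethylaluminium 12, C[Al](C)C; iodine, II
Why: Negishi Zr-catalysed carboalumination adds Me–Al syn across the terminal alkyne with Me on the internal carbon, and iodinolysis with retention gives the E-iodide (>98:2), which fixes the C7=C8 geometry.

Step 4
Reactants: 10 4-ethenyl-2-(furan-3-ylmethyl)furan; 14 (4E)-5-iodo-4-methylpent-4-en-1-ol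
Product: 16 (4E)-7-[5-(furan-3-ylmethyl)furan-3-yl]-4-methylhept-4-en-1-ol, via B-alkyl-9-BBN 15 (not isolated)
Conditions: 9-BBN (1.1 equiv), THF, 0 °C→rt; then 14, PdCl2(dppf) (5 mol %), 3 M aq NaOH, THF, 50 °C
Reagents that add atoms: none
Why: Anti-Markovnikov hydroboration with 9-BBN takes only the vinyl group (the furans are inert), and the B-alkyl Suzuki–Miyaura coupling joins C9 to C8 with retention of the E geometry and tolerates the free OH.

Step 5
Reactants: 16 (4E)-7-[5-(furan-3-ylmethyl)furan-3-yl]-4-methylhept-4-en-1-ol; 2 carbon tetrabromide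
Product: 17 4-[(3E)-7-bromo-4-methylhept-3-en-1-yl]-2-(furan-3-ylmethyl)furan
Conditions: CBr4, PPh3, 2,6-lutidine, CH2Cl2, 0 °C
Reagents that add atoms: carbon tetrabromide 2, BrC(Br)(Br)Br
Why: Appel reaction, an SN2 displacement of the alkoxyphosphonium ion at a primary carbon under buffered, near-neutral conditions that leave the furans and the trisubstituted alkene untouched.

Step 6
Reactants: 17 4-[(3E)-7-bromo-4-methylhept-3-en-1-yl]-2-(furan-3-ylmethyl)furan; 18 methyl (E)-but-2-enoate
Product: 21 methyl (3R,7E)-10-[5-(furan-3-ylmethyl)furan-3-yl]-3,7-dimethyldec-7-enoate, via Grignard reagent 19 (not isolated), via magnesium enolate 20 (not isolated)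
Conditions: Mg, Et2O, 35 °C; then CuBr·SMe2 (5 mol %), (S,R_p)-Josiphos SL-J001 (6 mol %), 18 (0.9 equiv, slow addition), t-BuOMe, −75 °C; aq NH4Cl
Reagents that add atoms: methyl (E)-but-2-enoate 18, C/C=C/C(=O)OC
Why: Cu/ferrocenyl-diphosphine-catalysed asymmetric conjugate addition of a primary alkyl Grignard reagent to methyl crotonate (known reaction type, typically 92–96 % ee), in which the chiral Cu(I) π-complex delivers the alkyl group to the Si face of C3 to give (R), 1,2-addition is suppressed at −75 °C, and the ester stays masked as enolate 20 until the quench.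

## Compound list
1 | furan-3-carbaldehyde | O=Cc1ccoc1 | starting material
2 | carbon tetrabromide | BrC(Br)(Br)Br | starting material
3 | 3-(2,2-dibromoethenyl)furan | BrC(Br)=Cc1ccoc1 | intermediate
4 | prop-2-yn-1-ol | C#CCO | starting material
5 | vinylmagnesium bromide | C=C[Mg]Br | starting material
6 | bromomagnesium (2Z)-3-(bromomagnesio)-2-ethenylprop-2-en-1-olate (chelated, Mg cis to CH2O) | C=C/C(CO[Mg]Br)=C/[Mg]Br | intermediate (not isolated)
7 | bromomagnesium (2Z)-3-(bromozincio)-2-ethenylprop-2-en-1-olate | C=C/C(CO[Mg]Br)=C/[Zn]Br | intermediate (not isolated)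
8 | bromomagnesium (2Z,4Z)-4-bromo-2-ethenyl-5-(furan-3-yl)penta-2,4-dien-1-olate | C=C/C(CO[Mg]Br)=C/C(Br)=C/c1ccoc1 | intermediate (not isolated)
9 | (2Z)-4-ethenyl-2-(furan-3-ylmethylidene)-2,5-dihydrofuran | C=CC1=C/C(=C/c2ccoc2)OC1 | intermediate (not isolated)
10 | 4-ethenyl-2-(furan-3-ylmethyl)furan | C=Cc1coc(Cc2ccoc2)c1 | intermediate
11 | pent-4-yn-1-ol | C#CCCCO | starting material
12 | trimethylaluminium | C[Al](C)C | starting material
13 | dimethylaluminium (4E)-5-(dimethylalumanyl)-4-methylpent-4-en-1-olate | C[Al](C)OCCC/C(C)=C/[Al](C)C | intermediate (not isolated)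
14 | (4E)-5-iodo-4-methylpent-4-en-1-ol | OCCC/C(C)=C/I | intermediate
15 | 9-{2-[5-(furan-3-ylmethyl)furan-3-yl]ethyl}-9-borabicyclo[3.3.1]nonane | C(Cc1coc(Cc2ccoc2)c1)B1C2CCCC1CCC2 | intermediate (not isolated)
16 | (4E)-7-[5-(furan-3-ylmethyl)furan-3-yl]-4-methylhept-4-en-1-ol | OCCC/C(C)=C/CCc1coc(Cc2ccoc2)c1 | intermediate
17 | 4-[(3E)-7-bromo-4-methylhept-3-en-1-yl]-2-(furan-3-ylmethyl)furan | BrCCC/C(C)=C/CCc1coc(Cc2ccoc2)c1 | intermediate
18 | methyl (E)-but-2-enoate (methyl crotonate) | C/C=C/C(=O)OC | starting material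
19 | {(4E)-7-[5-(furan-3-ylmethyl)furan-3-yl]-4-methylhept-4-en-1-yl}magnesium bromide | Br[Mg]CCC/C(C)=C/CCc1coc(Cc2ccoc2)c1 | intermediate (not isolated)
20 | bromomagnesium enolate of 21, (3R,7E), enolate C=C geometry irrelevant | COC(O[Mg]Br)=C[C@H](C)CCC/C(C)=C/CCc1coc(Cc2ccoc2)c1 | intermediate (not isolated)
21 | methyl (3R,7E)-10-[5-(furan-3-ylmethyl)furan-3-yl]-3,7-dimethyldec-7-enoate | COC(=O)C[C@H](C)CCC/C(C)=C/CCc1coc(Cc2ccoc2)c1 | target

## Step count and risks
Total steps: 6. Longest linear sequence: 5 (steps 1, 2, 4, 5, 6). Step 3 is a one-step side branch.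

**Step 2 (the proposed new annulation).**
- Risks: left-over vinyl metal competes for 3; 8 may couple a second time; ring closure may be slowed by Zn/Mg salts.
- The fallback sets out from 3, 4 and 5, returns at 10, and uses only known chemistry.
- The sequence is stopped after the carbomagnesiation, and 6 is quenched with I2 to give (2Z)-2-(iodomethylidene)but-3-en-1-ol F1.
- Separately, 3 is treated with n-BuLi (2.1 equiv, THF, −78 °C, second Corey–Fuchs stage). This gives lithium (furan-3-yl)acetylide F2, which water protonates to 3-ethynylfuran F3.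
- Sonogashira coupling of F1 with F3 (PdCl2(PPh3)2, CuI, Et3N) gives (2Z)-2-ethenyl-5-(furan-3-yl)pent-2-en-4-yn-1-ol F4.
- KOt-Bu in THF/t-BuOH cycloisomerises F4 through 9 to 10.

**Step 6 (late Grignard formation, ee and sense of induction).**
- Risks: Wurtz coupling on small scale; ee below 95 %; wrong ligand sense.
- The fallback sets out from 17 (through 19) and returns at 21. It replaces catalyst control by auxiliary control.
- (4R)-4-phenyl-1,3-oxazolidin-2-one is N-acylated with (E)-crotonyl chloride to give (4R)-3-[(2E)-but-2-enoyl]-4-phenyl-1,3-oxazolidin-2-one F5.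
- Grignard reagent 19 is added in the presence of stoichiometric CuBr·SMe2 (THF/Me2S, −40 °C). It attacks the Mg-chelated s-cis imide anti to the phenyl group, which is the Si face of C3.
- The product is (4R)-3-{(3R,7E)-10-[5-(furan-3-ylmethyl)furan-3-yl]-3,7-dimethyldec-7-enoyl}-4-phenyl-1,3-oxazolidin-2-one F6. Its minor diastereomer is removed on silica.
- NaOMe in MeOH at 0 °C gives 21 as one enantiomer.

**Step 4 (sensitive vinylfuran, one-pot borane coupling).**
- Risks: oligomerisation of 10; slow transmetalation from boron; protodeboronation.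
- The fallback sets out from 10 (through 15) and 14 and returns at 16. It separates the two events and changes the nucleophile to zinc.
- Borane 15 is oxidised (NaOH, H2O2) to 2-[5-(furan-3-ylmethyl)furan-3-yl]ethan-1-ol F7.
- F7 is converted (I2, PPh3, imidazole) to 2-(furan-3-ylmethyl)-4-(2-iodoethyl)furan F8.
- Zinc insertion (Zn dust, LiCl, THF) gives {2-[5-(furan-3-ylmethyl)furan-3-yl]ethyl}zinc iodide F9.
- F9 is coupled with 14 in a Negishi reaction (Pd(OAc)2/SPhos, slow addition so that the free OH is tolerated) to give 16.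

## Further compounds
F1 | step 2 | (2Z)-2-(iodomethylidene)but-3-en-1-ol | C=C/C(CO)=C/I
F2 | step 2 | lithium (furan-3-yl)acetylide | [Li]C#Cc1ccoc1
F3 | step 2 | 3-ethynylfuran | C#Cc1ccoc1
F4 | step 2 | (2Z)-2-ethenyl-5-(furan-3-yl)pent-2-en-4-yn-1-ol | C=C/C(CO)=C/C#Cc1ccoc1
F5 | step 6 | (4R)-3-[(2E)-but-2-enoyl]-4-phenyl-1,3-oxazolidin-2-one | C/C=C/C(=O)N1C(=O)OC[C@H]1c1ccccc1
F6 | step 6 | (4R)-3-{(3R,7E)-10-[5-(furan-3-ylmethyl)furan-3-yl]-3,7-dimethyldec-7-enoyl}-4-phenyl-1,3-oxazolidin-2-one | O=C(C[C@H](C)CCC/C(C)=C/CCc1coc(Cc2ccoc2)c1)N1C(=O)OC[C@H]1c1ccccc1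
F7 | step 4 | 2-[5-(furan-3-ylmethyl)furan-3-yl]ethan-1-ol | OCCc1coc(Cc2ccoc2)c1
F8 | step 4 | 2-(furan-3-ylmethyl)-4-(2-iodoethyl)furan | ICCc1coc(Cc2ccoc2)c1
F9 | step 4 | {2-[5-(furan-3-ylmethyl)furan-3-yl]ethyl}zinc iodide | I[Zn]CCc1coc(Cc2ccoc2)c1
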